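**Plan**

Numbering used below: lactone ring A is O–C3(=O)–C2=C1–C5–C4(Me)2; ring B is C5–C6–C7–C8(Me)–C9=C10(Me); ring C is C8–C9–C11–C12(Me)(CO2H)–C13(=CH2)–C14; C14 is the spiro carbon of tetronate ring D.
Retrosynthesis: tert-butyl ester and C1=C2 (sulfoxide elimination) last; then C8–C9 and C12–C13 together; then C14–ethynyl, ring D (Dieckmann) and its olefination; the C9/C11/C12 cyclopropane (allene plus carbenoid); lactone ring A; the C5 quaternary centre (Michael addition).
Enabling feature: C9=C10–C11–C12 is a homoallyl array ending at an ester-bearing carbon, so C9, C11 and C12 can be stored as an alkylidenecyclopropane that a radical at C8 opens. C13=CH2 beside C12 is the mark of a 6-exo-dig radical closure onto an ethynyl group on C14, and the C8 methyl is the mark of hydrogen-atom transfer to a 1,1-disubstituted alkene.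
Forward order: C5 centre, lactone ring A, allene, cyclopropane, ring D, then rings B and C together in one radical cascade, then unmasking of C1=C2 and the acid.
Stereochemistry: C5 from a catalytic asymmetric Michael addition; the tetronate CH(Me) from methyl D-lactate; C14 from alkynylation anti to that methyl; C8 and C12 in the cascade.

Key step: step 14

The cinchona catalyst of step 1 is used as whichever pseudoenantiomer delivers the (R)-adduct 3.

**Step 1**
Reactants: 1 diethyl 2-acetylpentanedioate; 2 but-3-en-2-one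
Product: 3 diethyl (2R)-2-acetyl-2-(3-oxobutyl)pentanedioate
Conditions: 9-O-benzylcupreine or 9-O-benzylcupreidine (6'-OH cinchona catalyst, 10 mol %; the one that delivers 2R), CH2Cl2, −20 °C
Reagents that add atoms: none
Why: Catalytic asymmetric Michael addition of an α-substituted β-ketoester to an enone; the bifunctional catalyst holds the enol and the enone in one hydrogen-bonded ion pair and so should set the C5 quaternary stereocentre.

**Step 2**
Reactants: 3 diethyl (2R)-2-acetyl-2-(3-oxobutyl)pentanedioate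
Product: 4 diethyl (2R)-2-acetyl-2-[2-(2-methyl-1,3-dioxolan-2-yl)ethyl]pentanedioate
Conditions: TMSOCH2CH2OTMS, TMSOTf (cat.), CH2Cl2, −78 °C
Reagents that add atoms: 1,2-bis(trimethylsilyloxy)ethane C[Si](C)(C)OCCO[Si](C)(C)C
Why: Silyl-mediated ketalisation should protect only the unhindered side-chain ketone, since the α-quaternary β-ketoester carbonyl is shielded and the low temperature suppresses aldol closure of the 1,5-diketone.

**Step 3**
Reactants: 4 diethyl (2R)-2-acetyl-2-[2-(2-methyl-1,3-dioxolan-2-yl)ethyl]pentanedioate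
Product: 6 ethyl (3R)-2-ethynyl-2-methyl-3-[2-(2-methyl-1,3-dioxolan-2-yl)ethyl]-6-oxooxane-3-carboxylate (both C2 epimers), via propargylic alcohol 5 (not isolated)
Conditions: HC≡CMgBr, THF, −78 to 0 °C; then PPTS (cat.), PhMe, 50 °C
Reagents that add atoms: ethynylmagnesium bromide C#C[Mg]Br
Why: Grignard 1,2-addition to the only free ketone followed by six-membered lactonisation onto the propanoate arm; the new carbinol centre is destroyed in step 4, so its configuration does not matter.

**Step 4**
Reactants: 6 ethyl (3R)-2-ethynyl-2-methyl-3-[2-(2-methyl-1,3-dioxolan-2-yl)ethyl]-6-oxooxane-3-carboxylate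
Product: 7 (4R)-4-(ethoxycarbonyl)-5-methyl-4-[2-(2-methyl-1,3-dioxolan-2-yl)ethyl]hepta-5,6-dienoic acid
Conditions: Pd2(dba)3·CHCl3 (2.5 mol %), PBu3, HCO2NH4, THF, 50 °C
Reagents that add atoms: none
Why: Palladium-catalysed formate hydrogenolysis of a tertiary propargylic ester: SN2'-type oxidative addition gives an allenylpalladium that is reduced to the 1,1-disubstituted allene, and the lactone leaving group is released as the free acid, which protects that arm in step 5.

**Step 5**
Reactants: 7 (4R)-4-(ethoxycarbonyl)-5-methyl-4-[2-(2-methyl-1,3-dioxolan-2-yl)ethyl]hepta-5,6-dienoic acid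
Product: 9 (5R)-5-(buta-2,3-dien-2-yl)-6,6-dimethyl-5-[2-(2-methyl-1,3-dioxolan-2-yl)ethyl]oxan-2-one, via hydroxy acid 8 (not isolated)
Conditions: MeMgBr (6 equiv), THF, 0 to 45 °C; aq. NaH2PO4; then PPTS (cat.), PhMe, 50 °C
Reagents that add atoms: methylmagnesium bromide C[Mg]Br
Why: Double Grignard addition to the neopentyl ethyl ester while the magnesium carboxylate of the other arm stays inert, then acid-catalysed δ-lactonisation (gem-dialkyl effect) to build ring A with C5 untouched.

**Step 6**
Reactants: 10 tert-butyl 2-methyl-3-oxobutanoate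
Product: 11 tert-butyl 2-diazopropanoate
Conditions: p-ABSA, DBU, MeCN, 0 °C to rt
Reagents that add atoms: 4-acetamidobenzenesulfonyl azide CC(=O)Nc1ccc(cc1)S(=O)(=O)N=[N+]=[N-]
Why: Regitz deacylative diazo transfer, in which the acetyl group leaves on the sulfonamide nitrogen.

**Step 7**
Reactants: 9 (5R)-5-(buta-2,3-dien-2-yl)-6,6-dimethyl-5-[2-(2-methyl-1,3-dioxolan-2-yl)ethyl]oxan-2-one; 11 tert-butyl 2-diazopropanoate
Product: 12 tert-butyl 2-{1-[(3R)-2,2-dimethyl-3-[2-(2-methyl-1,3-dioxolan-2-yl)ethyl]-6-oxooxan-3-yl]ethylidene}-1-methylcyclopropane-1-carboxylate (alkene and cyclopropane isomers)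
Conditions: Rh2(O2CCPh3)4 (1 mol %), CH2Cl2, −78 °C, slow addition of 11
Reagents that add atoms: none
Why: Rhodium-carbenoid cyclopropanation of the terminal, less hindered C=C of the allene, with bulky carboxylate ligands and low temperature to suppress the 1,2-hydride shift of the α-methyl carbenoid; all isomers are carried on because the cyclopropane stereochemistry is erased in step 14.

**Step 8**
Reactants: 12 tert-butyl 2-{1-[(3R)-2,2-dimethyl-3-[2-(2-methyl-1,3-dioxolan-2-yl)ethyl]-6-oxooxan-3-yl]ethylidene}-1-methylcyclopropane-1-carboxylate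
Product: 13 tert-butyl 2-{1-[(3R)-2,2-dimethyl-3-[2-(2-methyl-1,3-dioxolan-2-yl)ethyl]-6-oxo-5-(phenylsulfanyl)oxan-3-yl]ethylidene}-1-methylcyclopropane-1-carboxylate (C–S epimers)
Conditions: LDA, THF, −78 °C; then PhSSPh
Reagents that add atoms: diphenyl disulfide c1ccc(cc1)SSc1ccccc1
Why: Sulfenylation of the lactone enolate, the only enolisable site; the sulfide is a radical-inert, base-stable mask for the C1=C2 double bond, which would otherwise trap the C8 radical by 5-exo Giese addition in step 14.

**Step 9**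
Reactants: 13 tert-butyl 2-{1-[(3R)-2,2-dimethyl-3-[2-(2-methyl-1,3-dioxolan-2-yl)ethyl]-6-oxo-5-(phenylsulfanyl)oxan-3-yl]ethylidene}-1-methylcyclopropane-1-carboxylate
Product: 14 tert-butyl 2-{1-[(3R)-2,2-dimethyl-6-oxo-3-(3-oxobutyl)-5-(phenylsulfanyl)oxan-3-yl]ethylidene}-1-methylcyclopropane-1-carboxylate
Conditions: PPTS, acetone/H2O, 50 °C
Reagents that add atoms: water O
Why: Mild acetal hydrolysis that should leave the tert-butyl ester, the lactone and the alkylidenecyclopropane intact.

**Step 10**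
Reactants: 15 2-(diethoxyphosphoryl)acetic acid; 16 methyl (2R)-2-hydroxypropanoate
Product: 17 methyl (2R)-2-{[2-(diethoxyphosphoryl)acetyl]oxy}propanoate
Conditions: DCC, DMAP (cat.), CH2Cl2, 0 °C to rt
Reagents that add atoms: none
Why: Steglich esterification, which does not touch the lactate stereocentre.

**Step 11**
Reactants: 14 tert-butyl 2-{1-[(3R)-2,2-dimethyl-6-oxo-3-(3-oxobutyl)-5-(phenylsulfanyl)oxan-3-yl]ethylidene}-1-methylcyclopropane-1-carboxylate; 17 methyl (2R)-2-{[2-(diethoxyphosphoryl)acetyl]oxy}propanoate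
Product: 18 (2R)-1-methoxy-1-oxopropan-2-yl (2E)-3-methyl-5-[(3R)-3-{1-[2-(tert-butoxycarbonyl)-2-methylcyclopropylidene]ethyl}-2,2-dimethyl-6-oxo-5-(phenylsulfanyl)oxan-3-yl]pent-2-enoate
Conditions: 17, NaH, THF, 0 °C; then 14, 50 °C
Reagents that add atoms: none
Why: Horner–Wadsworth–Emmons olefination of the methyl ketone; the alkene geometry is irrelevant because step 12 goes through the dienolate.

**Step 12**
Reactants: 18 the lactate enoate
Product: 19 (5R)-4-hydroxy-5-methyl-3-{4-[(3R)-3-{1-[2-(tert-butoxycarbonyl)-2-methylcyclopropylidene]ethyl}-2,2-dimethyl-6-oxo-5-(phenylsulfanyl)oxan-3-yl]but-1-en-2-yl}furan-2(5H)-one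
Conditions: LiHMDS (3.2 equiv), THF, −78 to 0 °C; 1 M HCl
Reagents that add atoms: none
Why: Dieckmann (Lacey-type) cyclisation through the ester dienolate: γ-deprotonation of the methyl group syn to the carbonyl, then α-C-acylation by the lactate ester, gives the tetronic acid with a deconjugated 1,1-disubstituted alkene; the lactate centre should survive because ring closure is fast at low temperature and the tetronate anion is not enolisable at C5 of the furanone.

**Step 13**
Reactants: 19 the 3-alkenyl tetronic acid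
Product: 20 (3R,5R)-3-ethynyl-5-methyl-3-{4-[(3R)-3-{1-[2-(tert-butoxycarbonyl)-2-methylcyclopropylidene]ethyl}-2,2-dimethyl-6-oxo-5-(phenylsulfanyl)oxan-3-yl]but-1-en-2-yl}furan-2,4(3H,5H)-dione (ethynyl trans to the ring methyl)
Conditions: TMS-EBX, TBAF, THF, −78 °C to rt
Reagents that add atoms: 1-[(trimethylsilyl)ethynyl]-1,2-benziodoxol-3(1H)-one C[Si](C)(C)C#CI1OC(=O)c2ccccc12
Why: Electrophilic α-alkynylation of a cyclic 1,3-dicarbonyl with an ethynyl benziodoxolone generated in situ; the small reagent should attack the tetronate carbon anti to the adjacent ring methyl and so set the C14 quaternary stereocentre, and no base is used after this step.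

**Step 14**
Reactants: 20 the ethynyl tetronate bearing the 1,1-disubstituted alkene and the alkylidenecyclopropane
Product: 23 tert-butyl ester of 1,2-dihydro-2-(phenylsulfanyl)penicianstinoid C, via tertiary C8 radical 21 (not isolated), via ring-opened C12 radical 22 (not isolated)
Conditions: Fe(acac)3 (1 equiv), PhSiH3 (3 equiv), EtOH/THF 1:1, 0.01 M, 40 °C, degassed
Reagents that add atoms: none
Why: Proposed new method: hydrogen-atom transfer from the iron hydride to the 1,1-disubstituted alkene gives the tertiary C8 radical (installing the C8 methyl), which adds to the cyclopropylidene carbon C9; the tertiary cyclopropylcarbinyl radical at C10 then opens toward C12 (ester-stabilised tertiary radical), restoring C9=C10, and the C12 radical closes onto the C14 ethynyl group, the vinyl radical being quenched by the silane to the exocyclic methylene. The closest known reactions are metal-hydride hydrogen-atom-transfer radical cyclisations and the radical addition/ring-opening/cyclisation cascades of methylenecyclopropanes, including stannane- and samarium diiodide-mediated versions that end on alkynes. Ring B closes 6-endo-trig (5-exo attack at C10 would join two fully substituted carbons and leave a cyclopropyl radical) and ring C closes 6-exo-dig. C8 should be set in a chair-like transition state in which the C4 arm of the spiro-lactone at C5 is pseudoaxial, away from the vinylic methyl, and the bulky C14 substituent of the radical avoids the fully substituted cyclopropane carbon, which places the new methyl cis to C4; C12 should be set in the chair closure of ring C with the planar ester, not the methyl, in the axial site syn to the tetronate ketone. The step needs hydrogen-atom transfer to favour the 1,1-disubstituted alkene (the cyclopropylidene alkene is tetrasubstituted, the alkyne reacts slowly, and the lactone alkene is masked as the sulfide) and needs each cyclisation to outrun reduction of the radical, which high dilution and the preorganisation by ring B should secure.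

**Step 15**
Reactants: 23 tert-butyl ester of 1,2-dihydro-2-(phenylsulfanyl)penicianstinoid C
Product: 25 penicianstinoid C tert-butyl ester, via sulfoxide 24 (not isolated)
Conditions: NaIO4, MeOH/H2O, rt; then PhMe, CaCO3, 95 °C
Reagents that add atoms: none
Why: Periodate oxidises only sulfur, and thermal syn-elimination of the α-sulfinyl lactone (dehydrosulfenylation) can only give the C1=C2 double bond because C5 is quaternary.

**Step 16**
Reactants: 25 penicianstinoid C tert-butyl ester
Product: 26 penicianstinoid C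
Conditions: TFA/CH2Cl2 1:4, 0 °C to rt
Reagents that add atoms: none
Why: Acidolysis of the tert-butyl ester (E1 loss of isobutene) avoids base, so the epimerisable CH(Me) of ring D is safe, and the exocyclic methylene cannot migrate because both neighbours are quaternary.

**Compound list**

1 | diethyl 2-acetylpentanedioate | CCOC(=O)CCC(C(C)=O)C(=O)OCC | starting material
2 | but-3-en-2-one | CC(=O)C=C | starting material
3 | diethyl (2R)-2-acetyl-2-(3-oxobutyl)pentanedioate | CC(=O)[C@](C(=O)OCC)(CCC(=O)OCC)CCC(C)=O | intermediate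
4 | diethyl (2R)-2-acetyl-2-[2-(2-methyl-1,3-dioxolan-2-yl)ethyl]pentanedioate | CC(=O)[C@](C(=O)OCC)(CCC(=O)OCC)CCC1(C)OCCO1 | intermediate
5 | diethyl (2R)-2-(2-hydroxybut-3-yn-2-yl)-2-[2-(2-methyl-1,3-dioxolan-2-yl)ethyl]pentanedioate (carbinol epimers) | C#CC(C)(O)[C@](C(=O)OCC)(CCC(=O)OCC)CCC1(C)OCCO1 | intermediate
6 | ethyl (3R)-2-ethynyl-2-methyl-3-[2-(2-methyl-1,3-dioxolan-2-yl)ethyl]-6-oxooxane-3-carboxylate (C2 epimers) | C#CC2(C)OC(=O)CC[C@]2(C(=O)OCC)CCC1(C)OCCO1 | intermediate
7 | (4R)-4-(ethoxycarbonyl)-5-methyl-4-[2-(2-methyl-1,3-dioxolan-2-yl)ethyl]hepta-5,6-dienoic acid | C=C=C(C)[C@](C(=O)OCC)(CCC(=O)O)CCC1(C)OCCO1 | intermediate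
8 | (4R)-4-(2-hydroxypropan-2-yl)-5-methyl-4-[2-(2-methyl-1,3-dioxolan-2-yl)ethyl]hepta-5,6-dienoic acid | C=C=C(C)[C@](C(C)(C)O)(CCC(=O)O)CCC1(C)OCCO1 | intermediate
9 | (5R)-5-(buta-2,3-dien-2-yl)-6,6-dimethyl-5-[2-(2-methyl-1,3-dioxolan-2-yl)ethyl]oxan-2-one | C=C=C(C)[C@]1(CCC(=O)OC1(C)C)CCC2(C)OCCO2 | intermediate
10 | tert-butyl 2-methyl-3-oxobutanoate | CC(=O)C(C)C(=O)OC(C)(C)C | starting material
11 | tert-butyl 2-diazopropanoate | CC(=[N+]=[N-])C(=O)OC(C)(C)C | intermediate
12 | tert-butyl 2-{1-[(3R)-2,2-dimethyl-3-[2-(2-methyl-1,3-dioxolan-2-yl)ethyl]-6-oxooxan-3-yl]ethylidene}-1-methylcyclopropane-1-carboxylate (isomer mixture at the cyclopropane) | CC(=C1CC1(C)C(=O)OC(C)(C)C)[C@]2(CCC(=O)OC2(C)C)CCC3(C)OCCO3 | intermediate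
13 | the 5-(phenylsulfanyl) derivative of 12 (C–S epimers) | CC(=C1CC1(C)C(=O)OC(C)(C)C)[C@]2(CC(Sc4ccccc4)C(=O)OC2(C)C)CCC3(C)OCCO3 | intermediate
14 | tert-butyl 2-{1-[(3R)-2,2-dimethyl-6-oxo-3-(3-oxobutyl)-5-(phenylsulfanyl)oxan-3-yl]ethylidene}-1-methylcyclopropane-1-carboxylate | CC(=C1CC1(C)C(=O)OC(C)(C)C)[C@]2(CC(Sc3ccccc3)C(=O)OC2(C)C)CCC(C)=O | intermediate
15 | 2-(diethoxyphosphoryl)acetic acid | CCOP(=O)(CC(=O)O)OCC | starting material
16 | methyl (2R)-2-hydroxypropanoate (methyl D-lactate) | C[C@@H](O)C(=O)OC | starting material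
17 | methyl (2R)-2-{[2-(diethoxyphosphoryl)acetyl]oxy}propanoate | CCOP(=O)(CC(=O)O[C@H](C)C(=O)OC)OCC | intermediate
18 | lactate (2E)-enoate from 14 and 17 | CC(=C1CC1(C)C(=O)OC(C)(C)C)[C@]2(CC(Sc3ccccc3)C(=O)OC2(C)C)CC/C(C)=C/C(=O)O[C@H](C)C(=O)OC | intermediate
19 | (5R)-3-alkenyl tetronic acid (C3 carries CH2=C–CH2CH2–C5) | C=C(CC[C@]2(C(C)=C3CC3(C)C(=O)OC(C)(C)C)CC(Sc4ccccc4)C(=O)OC2(C)C)C1=C(O)[C@@H](C)OC1=O | intermediate
20 | (3R,5R)-3-ethynyl-3-alkenyl-5-methylfuran-2,4-dione, cascade substrate | C#C[C@@]1(C(=C)CC[C@]2(C(C)=C3CC3(C)C(=O)OC(C)(C)C)CC(Sc4ccccc4)C(=O)OC2(C)C)C(=O)O[C@H](C)C1=O | intermediate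
21 | tertiary C8 radical formed by hydrogen-atom transfer to 20 | C#C[C@@]1([C](C)CC[C@]2(C(C)=C3CC3(C)C(=O)OC(C)(C)C)CC(Sc4ccccc4)C(=O)OC2(C)C)C(=O)O[C@H](C)C1=O | intermediate
22 | ring-B cyclohexene carrying the ring-opened tertiary C12 α-ester radical | C#C[C@@]1([C@@]2(C)CC[C@@]3(CC(Sc4ccccc4)C(=O)OC3(C)C)C(C)=C2C[C](C)C(=O)OC(C)(C)C)C(=O)O[C@H](C)C1=O | intermediate
23 | tert-butyl ester of 1,2-dihydro-2-(phenylsulfanyl)penicianstinoid C | C=C1[C@](C)(C(=O)OC(C)(C)C)CC2=C(C)[C@]3(CC(Sc4ccccc4)C(=O)OC3(C)C)CC[C@]2(C)[C@@]12C(=O)O[C@H](C)C2=O | intermediate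
24 | sulfoxide of 23 | C=C1[C@](C)(C(=O)OC(C)(C)C)CC2=C(C)[C@]3(CC(S(=O)c4ccccc4)C(=O)OC3(C)C)CC[C@]2(C)[C@@]12C(=O)O[C@H](C)C2=O | intermediate
25 | penicianstinoid C tert-butyl ester | C=C1[C@](C)(C(=O)OC(C)(C)C)CC2=C(C)[C@]3(C=CC(=O)OC3(C)C)CC[C@]2(C)[C@@]12C(=O)O[C@H](C)C2=O | intermediate
26 | penicianstinoid C | C=C1[C@](C)(C(=O)O)CC2=C(C)[C@]3(C=CC(=O)OC3(C)C)CC[C@]2(C)[C@@]12C(=O)O[C@H](C)C2=O | target

**Count**

Total steps: 16. Longest linear sequence: 14 (steps 1–5, 7–9, 11–16; steps 6 and 10 prepare reagents 11 and 17).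

**Steps most likely to fail**

Step 14 (proposed new method). What may go wrong: the tertiary C8 radical is reduced, or shifts the C14 acyl group (Dowd–Beckwith-type migration), before it adds to the congested cyclopropylidene carbon, or it adds with poor facial selectivity at C8. Fallback, known reaction types only, sets out from allene 9 and returns at 23: the two bonds are made in two separate operations, C8–C9 by an intramolecular reductive Heck reaction and C12–C13 by a stannane-mediated 6-exo-dig cyclisation. Allene 9 is brominated (pyridinium tribromide, CH2Cl2, −78 °C) to the 2,3-dibromide F1, with a vinyl bromide at C9 and an allylic bromide at C11. tert-Butyl 2-(phenylselanyl)propanoate F2, made from tert-butyl 2-bromopropanoate and PhSeNa, is deprotonated with LDA and alkylated with F1 to the quaternary α-seleno ester F3. Sulfenylation as in step 8 gives the α-phenylsulfanyl lactone F4, deketalisation as in step 9 the methyl ketone F5, and olefination with 17 as in step 11 the lactate enoate F6. Pd(OAc)2/PPh3 with HCO2Na (DMF, 80 °C) then effects 6-exo carbopalladation of the β,β-disubstituted enoate with formate capture, closing ring B and setting C8 in the ring B diester F7. Dieckmann cyclisation as in step 12 gives the tetronic acid F8 and alkynylation as in step 13 the C14-ethynyl tetronate F9. Bu3SnH/AIBN (PhH, 80 °C) abstracts the phenylselanyl group to give the C12 radical 22, whose 6-exo-dig closure delivers 23.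

Step 12. What may go wrong: enolisation at the lactate carbon (loss of configuration, O-to-C acyl shift) competes with the slower vinylogous ring closure. Fallback, sets out from ketone 14 and returns at 19: the tetronate ring is made first and then condensed with the ketone. Methyl D-lactate 16 is acetylated (Ac2O, pyridine) to methyl (2R)-2-acetoxypropanoate F10, and Dieckmann cyclisation (LiHMDS, THF, −78 °C) gives (5R)-4-hydroxy-5-methylfuran-2(5H)-one F11. Knoevenagel condensation of F11 with 14 (piperidinium acetate, PhMe, 4 Å sieves, 80 °C) and tautomerisation of the alkylidene adduct to the dienol gives 19 without 17 or 18.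

Step 7. What may go wrong: the 1,2-hydride shift of the α-methyl carbenoid (to tert-butyl acrylate) outruns cyclopropanation of the hindered allene. Fallback, sets out from 9 and returns at 12: cyclopropanation with tert-butyl diazoacetate, which has no β-hydrogen (Rh2(OAc)4, CH2Cl2, rt), gives the des-methyl alkylidenecyclopropane ester F12. LDA (2.2 equiv) forms the lactone/cyclopropyl ester bis-enolate and MeI (1.0 equiv) alkylates the more basic cyclopropyl enolate to give 12.

**Further compounds**

F1 | step 14 | (5R)-5-[(Z)-3,4-dibromobut-2-en-2-yl]-6,6-dimethyl-5-[2-(2-methyl-1,3-dioxolan-2-yl)ethyl]oxan-2-one | C/C(=C(/Br)CBr)[C@]1(CCC(=O)OC1(C)C)CCC2(C)OCCO2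
F2 | step 14 | tert-butyl 2-(phenylselanyl)propanoate | CC([Se]c1ccccc1)C(=O)OC(C)(C)C
F3 | step 14 | quaternary α-seleno ester from F1 and F2 | C/C(=C(/Br)CC(C)([Se]c3ccccc3)C(=O)OC(C)(C)C)[C@]1(CCC(=O)OC1(C)C)CCC2(C)OCCO2
F4 | step 14 | α-phenylsulfanyl lactone of F3 | C/C(=C(/Br)CC(C)([Se]c3ccccc3)C(=O)OC(C)(C)C)[C@]1(CC(Sc4ccccc4)C(=O)OC1(C)C)CCC2(C)OCCO2
F5 | step 14 | methyl ketone from F4 | C/C(=C(/Br)CC(C)([Se]c3ccccc3)C(=O)OC(C)(C)C)[C@]1(CC(Sc4ccccc4)C(=O)OC1(C)C)CCC(C)=O
F6 | step 14 | lactate enoate from F5 and 17 | C/C(=C(/Br)CC(C)([Se]c3ccccc3)C(=O)OC(C)(C)C)[C@]1(CC(Sc4ccccc4)C(=O)OC1(C)C)CC/C(C)=C/C(=O)O[C@H](C)C(=O)OC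
F7 | step 14 | ring B diester from the reductive Heck closure | CC(C)(C)OC(=O)C(C)([Se]c5ccccc5)CC2=C(C)[C@]3(CC(Sc4ccccc4)C(=O)OC3(C)C)CC[C@]2(C)CC(=O)O[C@H](C)C(=O)OC
F8 | step 14 | tetronic acid from F7 | CC(C)(C)OC(=O)C(C)([Se]c5ccccc5)CC2=C(C)[C@]3(CC(Sc4ccccc4)C(=O)OC3(C)C)CC[C@]2(C)C1=C(O)[C@@H](C)OC1=O
F9 | step 14 | C14-ethynyl tetronate from F8 | CC(C)(C)OC(=O)C(C)([Se]c5ccccc5)CC2=C(C)[C@]3(CC(Sc4ccccc4)C(=O)OC3(C)C)CC[C@]2(C)[C@]1(C#C)C(=O)O[C@H](C)C1=O
F10 | step 12 | methyl (2R)-2-acetoxypropanoate | CC(=O)O[C@H](C)C(=O)OC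
F11 | step 12 | (5R)-4-hydroxy-5-methylfuran-2(5H)-one | C[C@H]1OC(=O)C=C1O
F12 | step 7 | tert-butyl 2-{1-[(3R)-2,2-dimethyl-3-[2-(2-methyl-1,3-dioxolan-2-yl)ethyl]-6-oxooxan-3-yl]ethylidene}cyclopropane-1-carboxylate | CC(=C1CC1C(=O)OC(C)(C)C)[C@]2(CCC(=O)OC2(C)C)CCC3(C)OCCO3
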